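Numbering used throughout (ring A = the cycloundecadiene): C1 = CH(OAc), C2=C3(Me) (Z), C4 = CH(O-angeloyl), C5H2, C6=C7(Me) (E), C8H2–C9H2–C10H2, C11(Me)2, ring bond C11–C1.
Retrosynthesis: the two ester C–O bonds are cut first, then the ring A bond C8–C9, then C4–C5, C3–C4 and C1–C11 of the open chain.
Forward: C1–C11 by reverse prenylation of but-2-ynal, C3–C4 by formylation of a Z-alkenyl iodide, C4–C5 by a vinylogous aldol that also brings in C6=C7–C8; ring A is then closed at C8–C9 and the esters are put on.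
Enabling feature: C8 is the allylic CH2 of E-C6=C7 (π-allyl from a C8 carbonate) and C9 is the terminus of the only monosubstituted alkene, the vinyl group on quaternary C11, so 9-BBN turns C9 into a primary alkyl nucleophile; the Z-C2=C3 unit with its two allylic oxygens and the gem-dimethyl C11 bend the chain so that C8 and C9 can meet.
Stereochemistry: C1 from reagent-controlled allylboration, Z-C2=C3 from hydroxyl-directed trans-hydroalumination/iodination, C4 and E-C6=C7 from a catalyst-controlled vinylogous Mukaiyama aldol, the Z-enoate from angelic acid itself.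

Key step: step 10

Assumption: in step 6 the (S,S)-bisphosphoramide is taken as the catalyst antipode that opens the Si face of the silicon-bound aldehyde; if the sense is the opposite, the (R,R)-catalyst is used with no other change.

Step 1
Reactants: 1 but-2-ynal; 2 3-methylbuta-1,2-diene
Product: 5 (4S)-3,3-dimethylhept-1-en-5-yn-4-ol, via prenylborane 3 (not isolated), via borinate 4 (not isolated)
Conditions: (−)-Ipc2BH [from (+)-α-pinene], 2, THF, −25 °C; then 1, Et2O, −78 °C; NaOH, H2O2
Reagents that add atoms: none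
Why: Brown allylboration with the prenylborane goes through a chair transition state with allylic transposition, so quaternary C11 and the C1 carbinol are formed together and the isopinocampheyl groups direct attack to the Si face of the ynal (4S here, which is the R centre C1 of the target once the alkyne has become an alkene).

Step 2
Reactants: 5 (4S)-3,3-dimethylhept-1-en-5-yn-4-ol
Product: 7 (4R,5Z)-6-iodo-3,3-dimethylhepta-1,5-dien-4-ol, via alkenylaluminate 6 (not isolated)
Conditions: NaAlH2(OCH2CH2OMe)2 (Red-Al), THF, 0 °C → rt; EtOAc; I2, THF, −78 °C; aq KNaC4H4O6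
Reagents that add atoms: iodine, II
Why: Alkoxide-directed trans-hydroalumination of the propargylic alcohol delivers hydride to C2 and aluminium to C3 inside a five-membered chelate, and iodinolysis with retention should give the alkenyl iodide with iodine cis to C1, which fixes the later Z-C2=C3 geometry.

Step 3
Reactants: 7 (4R,5Z)-6-iodo-3,3-dimethylhepta-1,5-dien-4-ol
Product: 8 tert-butyl{[(4R,5Z)-6-iodo-3,3-dimethylhepta-1,5-dien-4-yl]oxy}dimethylsilane
Conditions: TBSOTf, 2,6-lutidine, CH2Cl2, 0 °C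
Reagents that add atoms: tert-butyldimethylsilyl triflate (TBSOTf), CC(C)(C)[Si](C)(C)OS(=O)(=O)C(F)(F)F
Why: Silylation with the silyl triflate is the standard way to protect a hindered neopentyl-type secondary alcohol, and the ether withstands the organolithium, Lewis acid, hydride and palladium steps that follow.

Step 4
Reactants: 8 tert-butyl{[(4R,5Z)-6-iodo-3,3-dimethylhepta-1,5-dien-4-yl]oxy}dimethylsilane
Product: 11 (2Z,4R)-4-(tert-butyldimethylsilyloxy)-2,5,5-trimethylhepta-2,6-dienal, via alkenyllithium 9 (not isolated), via lithium hemiaminolate 10 (not isolated)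
Conditions: t-BuLi (2.1 equiv), Et2O, −78 °C; DMF, −78 → −40 °C; H2O
Reagents that add atoms: N,N-dimethylformamide, CN(C)C=O
Why: Iodine–lithium exchange and Bouveault formylation both proceed with retention at the alkenyl carbon, so C4 is introduced cis to C1, and ether at −78 °C with immediate trapping should keep the 1,4 O-to-C silyl shift of the Z-alkenyllithium from competing.

Step 5
Reactants: 12 ethyl tiglate
Product: 14 tert-butyl[(1-ethoxy-2-methylbuta-1,3-dien-1-yl)oxy]dimethylsilane, via lithium dienolate 13 (not isolated)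
Conditions: LiN(iPr)2, THF–DMPU, −78 °C; TBSCl, −78 °C → rt
Reagents that add atoms: tert-butyldimethylsilyl chloride, CC(C)(C)[Si](C)(C)Cl
Why: Kinetic γ-deprotonation of the enoate and O-silylation of the dienolate is the usual preparation of a silyl dienol ether for vinylogous aldol chemistry (the ketene acetal geometry is immaterial).

Step 6
Reactants: 11 (2Z,4R)-4-(tert-butyldimethylsilyloxy)-2,5,5-trimethylhepta-2,6-dienal; 14 tert-butyl[(1-ethoxy-2-methylbuta-1,3-dien-1-yl)oxy]dimethylsilane
Product: 16 ethyl (2E,5S,6Z,8R)-8-(tert-butyldimethylsilyloxy)-5-hydroxy-2,6,9,9-tetramethylundeca-2,6,10-trienoate, via trichlorosilyl ether 15 (not isolated)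
Conditions: SiCl4 (1.1 equiv), (S,S)-bisphosphoramide [two N,N'-dimethyl-1,1'-binaphthyl-2,2'-diamine phosphoramide units on an N,N'-dimethylpentane-1,5-diamine linker] (5 mol %), iPr2NEt (10 mol %), CH2Cl2, −78 °C; aq NaHCO3
Reagents that add atoms: none
Why: In this vinylogous Mukaiyama aldol the phosphoramide-bound trichlorosilyl cation activates the conjugated aldehyde and the dienol ether attacks through its γ-carbon in an open transition state, which should form C4–C5, give the E-2-methyl enoate (C6=C7–C8) and set C4 as S by catalyst-controlled Si-face attack, the remote C1 centre having little say.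

Step 7
Reactants: 16 ethyl (2E,5S,6Z,8R)-8-(tert-butyldimethylsilyloxy)-5-hydroxy-2,6,9,9-tetramethylundeca-2,6,10-trienoate
Product: 17 ethyl (2E,5S,6Z,8R)-8-(tert-butyldimethylsilyloxy)-2,6,9,9-tetramethyl-5-(triethylsilyloxy)undeca-2,6,10-trienoate
Conditions: TESCl, imidazole, DMF, 0 °C → rt
Reagents that add atoms: chlorotriethylsilane (TESCl), CC[Si](Cl)(CC)CC
Why: Routine silylation masks the C4 hydroxyl as an allylic ether that cannot ionise under palladium and does not consume the borane in step 10.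

Step 8
Reactants: 17 ethyl (2E,5S,6Z,8R)-8-(tert-butyldimethylsilyloxy)-2,6,9,9-tetramethyl-5-(triethylsilyloxy)undeca-2,6,10-trienoate
Product: 18 (2E,5S,6Z,8R)-8-(tert-butyldimethylsilyloxy)-2,6,9,9-tetramethyl-5-(triethylsilyloxy)undeca-2,6,10-trien-1-ol
Conditions: iBu2AlH (2.5 equiv), CH2Cl2, −78 °C; aq KNaC4H4O6
Reagents that add atoms: none
Why: 1,2-Reduction of the enoate by the aluminium hydride gives the E-allylic alcohol (C8–OH) without touching alkene geometry or the silyl ethers.

Step 9
Reactants: 18 (2E,5S,6Z,8R)-8-(tert-butyldimethylsilyloxy)-2,6,9,9-tetramethyl-5-(triethylsilyloxy)undeca-2,6,10-trien-1-ol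
Product: 19 (2E,5S,6Z,8R)-8-(tert-butyldimethylsilyloxy)-2,6,9,9-tetramethyl-5-(triethylsilyloxy)undeca-2,6,10-trien-1-yl methyl carbonate
Conditions: ClCO2Me, pyridine, CH2Cl2, 0 °C
Reagents that add atoms: methyl chloroformate, COC(=O)Cl
Why: Acylation of the primary allylic alcohol installs a carbonate that is both the leaving group for π-allyl formation and, after loss of CO2, the internal methoxide base for the boron-to-palladium transfer.

Step 10
Reactants: 19 (2E,5S,6Z,8R)-8-(tert-butyldimethylsilyloxy)-2,6,9,9-tetramethyl-5-(triethylsilyloxy)undeca-2,6,10-trien-1-yl methyl carbonate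
Product: 21 (1R,2Z,4S,6E)-1-(tert-butyldimethylsilyloxy)-3,7,11,11-tetramethyl-4-(triethylsilyloxy)cycloundeca-2,6-diene, via alkylborane 20 (not isolated)
Conditions: 9-borabicyclo[3.3.1]nonane (9-BBN, 1.05 equiv), THF, 0 °C → rt; then syringe-pump addition (to about 1 mM) to Pd2(dba)3·CHCl3 (10 mol %), P(2-furyl)3 (40 mol %), THF, 60 °C, no added base
Reagents that add atoms: none
Why: Proposed new method: 9-BBN adds to the only monosubstituted alkene (C9=C10, boron at C9), zerovalent palladium ionises the primary allylic carbonate to an η3-allyl(methoxo)palladium complex with loss of CO2, the methoxide carries the C9 alkyl group from boron to palladium within the same molecule, and C–C reductive elimination at the unsubstituted allyl terminus forms C8–C9. The closest known reaction types are the base-free Suzuki–Miyaura coupling of allylic carbonates with alkenyl- and arylboranes (also used for macrocyclic ring closure), the B-alkyl Suzuki–Miyaura macrocyclisation onto alkenyl iodides and the copper-catalysed allyl–alkyl coupling of B-alkyl-9-BBN reagents with allylic phosphates; the union of a B-alkyl group with a π-allyl terminus in a ring closure is the untested element. Ring A is closed as an eleven-membered carbocycle by reductive elimination from a twelve-membered palladacycle with the allyl unit endocyclic, so that C6=C7 stays in the ring, whereas bonding at C6 would give a nine-membered ring carrying an isopropenyl group and is disfavoured by substitution and strain. No stereocentre is formed, and the E geometry of C6=C7 should be kept because the syn η3-allyl complex born from the E carbonate should couple faster than it isomerises and the E-configured ring is the less strained one. The step needs chemoselective hydroboration (9-BBN leaves the two trisubstituted alkenes alone), cyclisation over oligomerisation (slow addition, the Z-C2=C3 turn and the gem-dimethyl group at C11) and reductive elimination over β-hydride loss from the C9 alkylpalladium (weakly donating P(2-furyl)3), and the silyl ethers at C1 and C4 cannot ionise as allylic esters would.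

Step 11
Reactants: 21 (1R,2Z,4S,6E)-1-(tert-butyldimethylsilyloxy)-3,7,11,11-tetramethyl-4-(triethylsilyloxy)cycloundeca-2,6-diene
Product: 22 (1R,2Z,4S,6E)-3,7,11,11-tetramethylcycloundeca-2,6-diene-1,4-diol
Conditions: TBAF (4 equiv), THF, rt → 45 °C; H2O
Reagents that add atoms: none
Why: Fluoride-mediated desilylation removes both silyl ethers before any ester is present, so the forcing conditions needed for the hindered C1 ether cannot cause acyl migration or ester cleavage.

Step 12
Reactants: 22 (1R,2Z,4S,6E)-3,7,11,11-tetramethylcycloundeca-2,6-diene-1,4-diol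
Product: 23 (1R,2Z,4S,6E)-1-hydroxy-3,7,11,11-tetramethylcycloundeca-2,6-dien-4-yl (2Z)-2-methylbut-2-enoate
Conditions: angelic acid (1.1 equiv), 2,4,6-trichlorobenzoyl chloride, Et3N, toluene, rt; then 22, 75 °C, no DMAP
Reagents that add atoms: angelic acid, C/C=C(/C)C(=O)O
Why: Yamaguchi-type esterification through the mixed anhydride without a nucleophilic catalyst is the established way to make angelates without Z-to-E isomerisation, and the bulky anhydride should acylate the C4 hydroxyl only because the C1 hydroxyl is neopentyl-like next to quaternary C11.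

Step 13
Reactants: 23 (1R,2Z,4S,6E)-1-hydroxy-3,7,11,11-tetramethylcycloundeca-2,6-dien-4-yl (2Z)-2-methylbut-2-enoate
Product: 24 (1R,2Z,4S,6E)-1-acetoxy-3,7,11,11-tetramethylcycloundeca-2,6-dien-4-yl (2Z)-2-methylbut-2-enoate
Conditions: Ac2O, pyridine, DMAP (catalytic), CH2Cl2, rt
Reagents that add atoms: acetic anhydride, CC(=O)OC(C)=O
Why: DMAP-catalysed acetylation is strong enough for the hindered C1 alcohol and mild enough at room temperature to leave the installed angelate and both ring alkenes unchanged.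

Compound list
1 | but-2-ynal | CC#CC=O | starting material
2 | 3-methylbuta-1,2-diene | CC(C)=C=C | starting material
3 | (3-methylbut-2-en-1-yl)bis(isopinocampheyl)borane, Ipc groups from (+)-α-pinene | CC(C)=CCB([C@@H]1C[C@@H]2C[C@@H](C2(C)C)[C@H]1C)[C@@H]1C[C@@H]2C[C@@H](C2(C)C)[C@H]1C | intermediate (not isolated)
4 | bis(isopinocampheyl)borinate of alcohol 5 | C=CC(C)(C)[C@H](OB([C@@H]1C[C@@H]2C[C@@H](C2(C)C)[C@H]1C)[C@@H]1C[C@@H]2C[C@@H](C2(C)C)[C@H]1C)C#CC | intermediate (not isolated)
5 | (4S)-3,3-dimethylhept-1-en-5-yn-4-ol | C=CC(C)(C)[C@H](O)C#CC | intermediate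
6 | sodium alkenylaluminate (five-membered O–Al–C3=C2–C1 chelate with two 2-methoxyethoxy groups on aluminium) | C=CC(C)(C)[C@@H]1O[Al-](OCCOC)(OCCOC)C(C)=C1.[Na+] | intermediate (not isolated)
7 | (4R,5Z)-6-iodo-3,3-dimethylhepta-1,5-dien-4-ol | C=CC(C)(C)[C@H](O)/C=C(\I)C | intermediate
8 | tert-butyl{[(4R,5Z)-6-iodo-3,3-dimethylhepta-1,5-dien-4-yl]oxy}dimethylsilane | C=CC(C)(C)[C@H](O[Si](C)(C)C(C)(C)C)/C=C(\I)C | intermediate
9 | Z-alkenyllithium from 8 (lithium in place of iodine) | C=CC(C)(C)[C@H](O[Si](C)(C)C(C)(C)C)/C=C(\[Li])C | intermediate (not isolated)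
10 | lithium hemiaminolate (DMF adduct of 9) | C=CC(C)(C)[C@H](O[Si](C)(C)C(C)(C)C)/C=C(/C)C(O[Li])N(C)C | intermediate (not isolated)
11 | (2Z,4R)-4-(tert-butyldimethylsilyloxy)-2,5,5-trimethylhepta-2,6-dienal | C=CC(C)(C)[C@H](O[Si](C)(C)C(C)(C)C)/C=C(/C)C=O | intermediate
12 | ethyl tiglate, ethyl (2E)-2-methylbut-2-enoate | C/C=C(\C)C(=O)OCC | starting material
13 | lithium dienolate of ethyl tiglate | C=CC(C)=C(OCC)O[Li] | intermediate (not isolated)
14 | tert-butyl[(1-ethoxy-2-methylbuta-1,3-dien-1-yl)oxy]dimethylsilane | C=CC(C)=C(OCC)O[Si](C)(C)C(C)(C)C | intermediate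
15 | trichlorosilyl ether of 16 | C=CC(C)(C)[C@H](O[Si](C)(C)C(C)(C)C)/C=C(/C)[C@@H](O[Si](Cl)(Cl)Cl)C/C=C(\C)C(=O)OCC | intermediate (not isolated)
16 | ethyl (2E,5S,6Z,8R)-8-(tert-butyldimethylsilyloxy)-5-hydroxy-2,6,9,9-tetramethylundeca-2,6,10-trienoate | C=CC(C)(C)[C@H](O[Si](C)(C)C(C)(C)C)/C=C(/C)[C@@H](O)C/C=C(\C)C(=O)OCC | intermediate
17 | ethyl (2E,5S,6Z,8R)-8-(tert-butyldimethylsilyloxy)-2,6,9,9-tetramethyl-5-(triethylsilyloxy)undeca-2,6,10-trienoate | C=CC(C)(C)[C@H](O[Si](C)(C)C(C)(C)C)/C=C(/C)[C@@H](O[Si](CC)(CC)CC)C/C=C(\C)C(=O)OCC | intermediate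
18 | (2E,5S,6Z,8R)-8-(tert-butyldimethylsilyloxy)-2,6,9,9-tetramethyl-5-(triethylsilyloxy)undeca-2,6,10-trien-1-ol | C=CC(C)(C)[C@H](O[Si](C)(C)C(C)(C)C)/C=C(/C)[C@@H](O[Si](CC)(CC)CC)C/C=C(\C)CO | intermediate
19 | methyl carbonate of 18 | C=CC(C)(C)[C@H](O[Si](C)(C)C(C)(C)C)/C=C(/C)[C@@H](O[Si](CC)(CC)CC)C/C=C(\C)COC(=O)OC | intermediate
20 | B-alkyl-9-BBN from 19 (boron on the former vinyl terminus, C9) | C(CC(C)(C)[C@H](O[Si](C)(C)C(C)(C)C)/C=C(/C)[C@@H](O[Si](CC)(CC)CC)C/C=C(\C)COC(=O)OC)B1C2CCCC1CCC2 | intermediate (not isolated)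
21 | (1R,2Z,4S,6E)-1-(tert-butyldimethylsilyloxy)-3,7,11,11-tetramethyl-4-(triethylsilyloxy)cycloundeca-2,6-diene | CC[Si](CC)(CC)O[C@H]1C/C=C(\C)CCCC(C)(C)[C@H](O[Si](C)(C)C(C)(C)C)/C=C\1C | intermediate
22 | (1R,2Z,4S,6E)-3,7,11,11-tetramethylcycloundeca-2,6-diene-1,4-diol | O[C@H]1C/C=C(\C)CCCC(C)(C)[C@H](O)/C=C\1C | intermediate
23 | (1R,2Z,4S,6E)-1-hydroxy-3,7,11,11-tetramethylcycloundeca-2,6-dien-4-yl (2Z)-2-methylbut-2-enoate | C/C=C(/C)C(=O)O[C@H]1C/C=C(\C)CCCC(C)(C)[C@H](O)/C=C\1C | intermediate
24 | (1R,2Z,4S,6E)-1-acetoxy-3,7,11,11-tetramethylcycloundeca-2,6-dien-4-yl (2Z)-2-methylbut-2-enoate, systematically (1S,2Z,4R,9E)-4-acetoxy-2,5,5,9-tetramethylcycloundeca-2,9-dien-1-yl (2Z)-2-methylbut-2-enoate | C/C=C(/C)C(=O)O[C@H]1C/C=C(\C)CCCC(C)(C)[C@H](OC(C)=O)/C=C\1C | target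

Total step count: 13. Longest linear sequence: 12 (steps 1–4 and 6–13; step 5 prepares the dienol ether).

Steps most likely to fail

Step 10 (ring closure, proposed new method). β-Hydride elimination or protodeboronation at C9 may overtake C–C reductive elimination, oligomerisation may win over ring closure, or syn–anti isomerisation of the allyl unit may erode the E geometry at C6=C7. The fallback uses known chemistry (sulfonyl-carbanion allylation and reductive desulfonylation) and sets out from ester 17. Hydroboration–oxidation of the vinyl group (9-BBN, THF; NaBO3·4H2O) should give ethyl (2E,5S,6Z,8R)-8-(tert-butyldimethylsilyloxy)-11-hydroxy-2,6,9,9-tetramethyl-5-(triethylsilyloxy)undeca-2,6-dienoate F1. I2, PPh3 and imidazole convert it into the 11-iodide F2, and PhSO2Na in DMF into the 11-(phenylsulfonyl) ester F3. iBu2AlH reduces the ester to the allylic alcohol F4, and MsCl, LiCl and 2,4,6-collidine in DMF give the allylic chloride F5. LiN(iPr)2 under high dilution (THF, −78 → 0 °C) closes ring A by alkylation of the C9 sulfonyl carbanion with the C8 allylic chloride to the macrocyclic 9-(phenylsulfonyl) bis(silyl ether) F6 (C9 epimers). Na(Hg), Na2HPO4, MeOH then removes the sulfonyl group and comes back to the route at 21.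

Step 6 (vinylogous aldol). Facial selectivity at the aldehyde may be poor, or the Z-enal may isomerise to the E-enal under the chlorosilane Lewis acid before it is attacked. The fallback sets out from enal 11. Brown allylboration with (−)-Ipc2B(allyl) (Et2O, −78 °C; NaOH, H2O2; Si-face attack) should give (4S,5Z,7R)-7-(tert-butyldimethylsilyloxy)-5,8,8-trimethyldeca-1,5,9-trien-4-ol F7. TESCl and imidazole give its triethylsilyl ether F8. Cross-metathesis with methacrolein (second-generation Hoveyda–Grubbs catalyst, CH2Cl2, 40 °C) should engage only the new allyl terminus, since the vinyl group on quaternary C11 is expected to stay out, and give (2E,5S,6Z,8R)-8-(tert-butyldimethylsilyloxy)-2,6,9,9-tetramethyl-5-(triethylsilyloxy)undeca-2,6,10-trienal F9. Luche reduction (NaBH4, CeCl3·7H2O, MeOH) comes back to the route at 18.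

Step 12 (angeloylation of the diol). The acylating agent may not discriminate enough between the C4 and C1 hydroxyl groups, or the angeloyl unit may isomerise to the E (tigloyl) form during activation. The fallback sets out from bis(silyl ether) 21 and replaces site-selective acylation by orthogonal deprotection and direct esterification by a Z-selective olefination. PPTS in MeOH at 0 °C should cleave only the triethylsilyl ether to (1S,2Z,4R,9E)-4-(tert-butyldimethylsilyloxy)-2,5,5,9-tetramethylcycloundeca-2,9-dien-1-ol F10. DCC and DMAP with 2-[bis(2,2,2-trifluoroethoxy)phosphoryl]propanoic acid give the phosphonopropanoate ester F11. Still–Gennari olefination with acetaldehyde (KN(SiMe3)2, 18-crown-6, THF, −78 °C) builds the Z-2-methylbut-2-enoate in place to give the angelate silyl ether F12. HF·pyridine in THF removes the remaining silyl group and comes back to the route at 23.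

Further compounds
F1 | step 10 | ethyl (2E,5S,6Z,8R)-8-(tert-butyldimethylsilyloxy)-11-hydroxy-2,6,9,9-tetramethyl-5-(triethylsilyloxy)undeca-2,6-dienoate | OCCC(C)(C)[C@H](O[Si](C)(C)C(C)(C)C)/C=C(/C)[C@@H](O[Si](CC)(CC)CC)C/C=C(\C)C(=O)OCC
F2 | step 10 | ethyl (2E,5S,6Z,8R)-8-(tert-butyldimethylsilyloxy)-11-iodo-2,6,9,9-tetramethyl-5-(triethylsilyloxy)undeca-2,6-dienoate | ICCC(C)(C)[C@H](O[Si](C)(C)C(C)(C)C)/C=C(/C)[C@@H](O[Si](CC)(CC)CC)C/C=C(\C)C(=O)OCC
F3 | step 10 | ethyl (2E,5S,6Z,8R)-8-(tert-butyldimethylsilyloxy)-2,6,9,9-tetramethyl-11-(phenylsulfonyl)-5-(triethylsilyloxy)undeca-2,6-dienoate | O=S(=O)(CCC(C)(C)[C@H](O[Si](C)(C)C(C)(C)C)/C=C(/C)[C@@H](O[Si](CC)(CC)CC)C/C=C(\C)C(=O)OCC)c1ccccc1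
F4 | step 10 | (2E,5S,6Z,8R)-8-(tert-butyldimethylsilyloxy)-2,6,9,9-tetramethyl-11-(phenylsulfonyl)-5-(triethylsilyloxy)undeca-2,6-dien-1-ol | O=S(=O)(CCC(C)(C)[C@H](O[Si](C)(C)C(C)(C)C)/C=C(/C)[C@@H](O[Si](CC)(CC)CC)C/C=C(\C)CO)c1ccccc1
F5 | step 10 | allylic chloride of F4 (C8–Cl) | O=S(=O)(CCC(C)(C)[C@H](O[Si](C)(C)C(C)(C)C)/C=C(/C)[C@@H](O[Si](CC)(CC)CC)C/C=C(\C)CCl)c1ccccc1
F6 | step 10 | (1R,2Z,4S,6E)-1-(tert-butyldimethylsilyloxy)-3,7,11,11-tetramethyl-9-(phenylsulfonyl)-4-(triethylsilyloxy)cycloundeca-2,6-diene | CC[Si](CC)(CC)O[C@H]1C/C=C(\C)CC(S(=O)(=O)c2ccccc2)CC(C)(C)[C@H](O[Si](C)(C)C(C)(C)C)/C=C\1C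
F7 | step 6 | (4S,5Z,7R)-7-(tert-butyldimethylsilyloxy)-5,8,8-trimethyldeca-1,5,9-trien-4-ol | C=CC(C)(C)[C@H](O[Si](C)(C)C(C)(C)C)/C=C(/C)[C@@H](O)CC=C
F8 | step 6 | triethylsilyl ether of F7 | C=CC(C)(C)[C@H](O[Si](C)(C)C(C)(C)C)/C=C(/C)[C@@H](O[Si](CC)(CC)CC)CC=C
F9 | step 6 | (2E,5S,6Z,8R)-8-(tert-butyldimethylsilyloxy)-2,6,9,9-tetramethyl-5-(triethylsilyloxy)undeca-2,6,10-trienal | C=CC(C)(C)[C@H](O[Si](C)(C)C(C)(C)C)/C=C(/C)[C@@H](O[Si](CC)(CC)CC)C/C=C(\C)C=O
F10 | step 12 | (1S,2Z,4R,9E)-4-(tert-butyldimethylsilyloxy)-2,5,5,9-tetramethylcycloundeca-2,9-dien-1-ol | O[C@H]1C/C=C(\C)CCCC(C)(C)[C@H](O[Si](C)(C)C(C)(C)C)/C=C\1C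
F11 | step 12 | (1S,2Z,4R,9E)-4-(tert-butyldimethylsilyloxy)-2,5,5,9-tetramethylcycloundeca-2,9-dien-1-yl 2-[bis(2,2,2-trifluoroethoxy)phosphoryl]propanoate | CC(C(=O)O[C@H]1C/C=C(\C)CCCC(C)(C)[C@H](O[Si](C)(C)C(C)(C)C)/C=C\1C)P(=O)(OCC(F)(F)F)OCC(F)(F)F
F12 | step 12 | (1S,2Z,4R,9E)-4-(tert-butyldimethylsilyloxy)-2,5,5,9-tetramethylcycloundeca-2,9-dien-1-yl (2Z)-2-methylbut-2-enoate | C/C=C(/C)C(=O)O[C@H]1C/C=C(\C)CCCC(C)(C)[C@H](O[Si](C)(C)C(C)(C)C)/C=C\1C
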